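**Plan**

- Atom names (cleistanthane numbering): ring C is C8(OOH)–C9=C11–C12(=O)–C13(Me)=C14(vinyl); ring B is C5(isopropenyl)–C6–C7–C8–C9–C10; C10 carries a methyl group and the propanoate chain C1–C3.
- Retrosynthetic cuts, in order: O–C8; then C8–C9 and C11–C12 together (rings B and C at once); then C14–vinyl and C13–C14 of a cyclobutenone that is held by a temporary C8–C12 bond; then C7–C8; then C10–C1 and C5–C4 on a temporary cyclohexanone ring held by the non-target bond C7–C11.
- Enabling feature: the C12 oxygen and C8 are para in ring C, and C8–C9 is the bond shared by rings B and C. Ring C is therefore a four-carbon unit C12–C13–C14–C8 (a cyclobutenone, i.e. a masked vinylketene) plus the two-carbon alkyne C9≡C11, which hangs on quaternary C10 four atoms (C7, C6, C5, C10) from C8, so one metal insertion closes both rings and gives the C12 phenol.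
- Forward order: the temporary ring C9–C10–C5–C6–C7–C11 is made from 2-methylcyclohexenone and cut between C7 and C11 (epoxy-ketone fragmentation), which leaves the ethynyl group on C10 and an aldehyde at C7. C8 and C14 are then added, the cyclobutenone is built, rings B and C are closed together, and the hydroperoxide is introduced last.
- Stereochemistry: C5 by catalytic asymmetric conjugate addition; C10 relayed from C5 (acrylate anti to isopropenyl on the temporary ring); C8 relayed from C10 in the final photooxygenation.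

Key step: step 10

Remark: C8 (the sp3 carbon of the four-membered ring) in 18, 20 and 21 and the epoxide carbons of 8 and 9 are carried as epimer mixtures, because these centres are destroyed in steps 10 and 5; their SMILES leave them undefined.

**Route**

Step 1
Reactants: 1 2-methylcyclohex-2-en-1-one; 2 isopropenylmagnesium bromide
Product: 4 (2R,3S)-2-methyl-3-(prop-1-en-2-yl)cyclohexan-1-one, via bromomagnesium enolate 3 (not isolated)
Conditions: Cu(OTf)2 (3 mol %), chiral C2-symmetric 4,5-diphenylimidazolinium salt as NHC precursor (4 mol %, the enantiomer that leads to 3S), Et2O, −30 °C; then aq. NH4Cl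
Reagents that add atoms: isopropenylmagnesium bromide, C=C(C)[Mg]Br
Why: Copper-catalysed asymmetric conjugate addition of a Grignard reagent to an α-substituted cyclic enone, in which the chiral NHC–copper complex selects the enone face and so sets C5 (ring carbon 3, S); protonation of enolate 3 should give mainly the trans ketone, whose C2 centre is erased in step 2.

Step 2
Reactants: 4 (2R,3S)-2-methyl-3-(prop-1-en-2-yl)cyclohexan-1-one; 5 methyl acrylate
Product: 6 methyl 3-[(1R,6R)-1-methyl-2-oxo-6-(prop-1-en-2-yl)cyclohexyl]propanoate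
Conditions: 5 (1.5 equiv), KOt-Bu (0.1 equiv), t-BuOH/THF, 0 °C to rt
Reagents that add atoms: methyl acrylate, C=CC(=O)OC
Why: Base-catalysed Michael addition through the more substituted enolate (as in Robinson annulations of 2,3-dialkylcyclohexanones), in which the acrylate should enter anti to the neighbouring isopropenyl group (pseudoaxial in the enolate to avoid allylic strain), so that C10 is set with methyl cis to isopropenyl.

Step 3
Reactants: 6 methyl 3-[(1R,6R)-1-methyl-2-oxo-6-(prop-1-en-2-yl)cyclohexyl]propanoate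
Product: 7 methyl 3-[(1R,6R)-1-methyl-2-oxo-6-(prop-1-en-2-yl)cyclohex-3-en-1-yl]propanoate
Conditions: 2-iodoxybenzoic acid (IBX, 2.5 equiv), DMSO/toluene, 70 °C
Reagents that add atoms: none
Why: IBX-mediated α,β-dehydrogenation of a ketone can only take place on the C11/C7 side because C10 is quaternary, and it touches no stereocentre.

Step 4
Reactants: 7 methyl 3-[(1R,6R)-1-methyl-2-oxo-6-(prop-1-en-2-yl)cyclohex-3-en-1-yl]propanoate
Product: 8 methyl 3-[(3R,4R)-3-methyl-2-oxo-4-(prop-1-en-2-yl)-7-oxabicyclo[4.1.0]heptan-3-yl]propanoate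
Conditions: t-BuOOH (in decane), DBU, CH2Cl2, 0 °C to rt
Reagents that add atoms: tert-butyl hydroperoxide, CC(C)(C)OO
Why: Nucleophilic (Weitz–Scheffer) epoxidation attacks only the electron-poor enone and leaves the isopropenyl group and the ester alone; both epoxide diastereomers serve in step 5.

Step 5
Reactants: 8 methyl 3-[(3R,4R)-3-methyl-2-oxo-4-(prop-1-en-2-yl)-7-oxabicyclo[4.1.0]heptan-3-yl]propanoate
Product: 10 methyl (4R,5R)-4-ethynyl-4-methyl-7-oxo-5-(prop-1-en-2-yl)heptanoate, via epoxy tosylhydrazone 9 (not isolated)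
Conditions: TsNHNH2 (1.05 equiv), AcOH/CH2Cl2 (1:1), −20 °C to rt
Reagents that add atoms: none
Why: Eschenmoser–Tanabe fragmentation, in which hydrazone 9 opens the epoxide and then loses sulfinate and dinitrogen, cuts the temporary C7–C11 bond and leaves the ethynyl group on quaternary C10 and the aldehyde at C7 without touching C5 or C10.

Step 6
Reactants: 10 methyl (4R,5R)-4-ethynyl-4-methyl-7-oxo-5-(prop-1-en-2-yl)heptanoate; 11 2,2-dimethyl-1,3-dioxane-4,6-dione (Meldrum's acid)
Product: 13 methyl (4R,5R)-7-(2,2-dimethyl-4,6-dioxo-1,3-dioxan-5-yl)-4-ethynyl-4-methyl-5-(prop-1-en-2-yl)heptanoate, via alkylidene dioxanedione 12 (not isolated)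
Conditions: 11 (1.1 equiv), diethyl 2,6-dimethyl-1,4-dihydropyridine-3,5-dicarboxylate (1.1 equiv), L-proline (20 mol %), EtOH, rt
Reagents that add atoms: 2,2-dimethyl-1,3-dioxane-4,6-dione, CC1(C)OC(=O)CC(=O)O1
Why: Organocatalytic reductive alkylation (Knoevenagel condensation, then transfer hydrogenation of the strongly electrophilic alkylidene 12 by the dihydropyridine) adds C8 and C14 in one pot and leaves the alkyne, the isopropenyl group and the ester untouched.

Step 7
Reactants: 13 methyl (4R,5R)-7-(2,2-dimethyl-4,6-dioxo-1,3-dioxan-5-yl)-4-ethynyl-4-methyl-5-(prop-1-en-2-yl)heptanoate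
Product: 14 (5R,6R)-6-ethynyl-9-methoxy-6-methyl-9-oxo-5-(prop-1-en-2-yl)nonanoic acid
Conditions: pyridine/H2O (10:1), 100 °C
Reagents that add atoms: water, O
Why: Hydrolytic opening of the dioxanedione and decarboxylation of the resulting malonic half acid give the acid under conditions that the methyl ester should survive.

Step 8
Reactants: 14 (5R,6R)-6-ethynyl-9-methoxy-6-methyl-9-oxo-5-(prop-1-en-2-yl)nonanoic acid; 15 1-ethoxyprop-1-yne
Product: 18 methyl (4R,5R)-7-(2-ethoxy-3-methyl-4-oxocyclobut-2-en-1-yl)-4-ethynyl-4-methyl-5-(prop-1-en-2-yl)heptanoate, via acid chloride 16 (not isolated), via ketene 17 (not isolated)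
Conditions: 1-chloro-N,N,2-trimethylprop-1-en-1-amine, CH2Cl2, 0 °C to rt; then 15 (3 equiv), Et3N (slow addition), Et2O, 0 °C to rt
Reagents that add atoms: 1-ethoxyprop-1-yne, CCOC#CC
Why: Neutral acid chloride formation, dehydrochlorination to the aldoketene and ketene–ynol ether [2+2] cycloaddition, in which the nucleophilic methyl-bearing alkyne carbon attacks the ketene carbonyl carbon (C14) and so fixes the 2-methyl-3-ethoxy-4-alkyl pattern; the electron-rich ynol ether should outrun the tethered unactivated alkene and alkyne.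

Step 9
Reactants: 18 methyl (4R,5R)-7-(2-ethoxy-3-methyl-4-oxocyclobut-2-en-1-yl)-4-ethynyl-4-methyl-5-(prop-1-en-2-yl)heptanoate; 19 vinylmagnesium bromide
Product: 21 methyl (4R,5R)-7-(2-ethenyl-3-methyl-4-oxocyclobut-2-en-1-yl)-4-ethynyl-4-methyl-5-(prop-1-en-2-yl)heptanoate, via tertiary cyclobutenol 20 (not isolated)
Conditions: 19 (1.5 equiv), CeCl3 (1.5 equiv), THF, −78 °C; then 1 M HCl, 0 °C
Reagents that add atoms: vinylmagnesium bromide, C=C[Mg]Br; water, O
Why: Organocerium 1,2-addition to the vinylogous ester carbonyl (faster than attack on the methyl ester at −78 °C) followed by acid hydrolysis with allylic transposition (Stork–Danheiser type) places the vinyl group on C14 and moves the carbonyl to C12.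

Step 10
Reactants: 21 methyl (4R,5R)-7-(2-ethenyl-3-methyl-4-oxocyclobut-2-en-1-yl)-4-ethynyl-4-methyl-5-(prop-1-en-2-yl)heptanoate
Product: 23 methyl 3-[(1R,2R)-5-ethenyl-7-hydroxy-1,6-dimethyl-2-(prop-1-en-2-yl)-1,2,3,4-tetrahydronaphthalen-1-yl]propanoate, via cross-conjugated dienone 22 (not isolated)
Conditions: Ni(cod)2 (10 mol %), THF (0.01 M), 0 °C to rt
Reagents that add atoms: none
Why: Proposed new method: zerovalent nickel should insert into the strained acyl–C(sp3) bond C12–C8 of the cyclobutenone to give a nickelacyclopentenone (an η4-vinylketene complex), the tethered alkyne then inserts into the Ni–C8 bond and reductive elimination joins C11 to the acyl carbon C12, so that the net event is a [4+2] union of the masked vinylketene C12–C13–C14–C8 with C9≡C11, after which dienone 22 tautomerises to phenol 23. The closest known reaction type is the intermolecular nickel-catalysed [4+2] benzannulation of cyclobutenones with alkynes (and, thermally, the vinylketene–alkyne benzannulation); new here are the intramolecular mode through a tether on the cyclobutenone sp3 carbon and a terminal alkyne that sits on a quaternary carbon. Ring B closes by 6-exo-dig migratory insertion (C8–C9) and ring C by C–C reductive elimination from the resulting seven-membered nickelacycle (C11–C12). No lasting stereocentre is formed, since C8 becomes an arene carbon and both C8 epimers of 21 converge, while C5 and C10 are not touched. The step needs regioselectivity (C9 to C8, C11 to C12) and chemoselectivity for the cyclobutenone C–C bond over the alkyne C–H bond, the two alkenes and the ester; the four-atom tether C7–C6–C5–C10 secures the first, because the reverse insertion would demand a bridged seven-membered ring, and ring strain together with high dilution (against alkyne oligomerisation) should secure the second. Release of cyclobutenone strain and aromatisation drive the reaction.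

Step 11
Reactants: 23 methyl 3-[(1R,2R)-5-ethenyl-7-hydroxy-1,6-dimethyl-2-(prop-1-en-2-yl)-1,2,3,4-tetrahydronaphthalen-1-yl]propanoate
Product: 24 trigonochinene C
Conditions: O2, rose bengal (cat.), green LED, MeOH, −20 °C
Reagents that add atoms: dioxygen, O=O
Why: Dearomative photooxygenation of a para-alkylphenol by singlet oxygen (addition across C12/C8 and opening to the para-hydroperoxy dienone, as known for estrogens) should place oxygen on C8 anti to the C10 propanoate chain, which is expected to sit pseudoaxial to avoid the peri hydrogen on C11, that is syn to the C10 methyl group, giving the (R)-hydroperoxide; the electron-rich phenol should react faster than the 1,1-disubstituted alkene or the twisted styrene.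

**Compound list**

1 | 2-methylcyclohex-2-en-1-one | CC1=CCCCC1=O | starting material
2 | isopropenylmagnesium bromide (prop-1-en-2-ylmagnesium bromide) | C=C(C)[Mg]Br | starting material
3 | bromomagnesium enolate of 4 (C1–C2 enolate) | Br[Mg]OC1=C(C)[C@@H](C(=C)C)CCC1 | intermediate
4 | (2R,3S)-2-methyl-3-(prop-1-en-2-yl)cyclohexan-1-one (trans; the C2 epimer is of no consequence) | O=C1CCC[C@H](C(=C)C)[C@H]1C | intermediate
5 | methyl acrylate | C=CC(=O)OC | starting material
6 | methyl 3-[(1R,6R)-1-methyl-2-oxo-6-(prop-1-en-2-yl)cyclohexyl]propanoate | O=C1CCC[C@H](C(=C)C)[C@@]1(C)CCC(=O)OC | intermediate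
7 | methyl 3-[(1R,6R)-1-methyl-2-oxo-6-(prop-1-en-2-yl)cyclohex-3-en-1-yl]propanoate | O=C1C=CC[C@H](C(=C)C)[C@@]1(C)CCC(=O)OC | intermediate
8 | methyl 3-[(3R,4R)-3-methyl-2-oxo-4-(prop-1-en-2-yl)-7-oxabicyclo[4.1.0]heptan-3-yl]propanoate (epoxide diastereomers) | O=C1C2OC2C[C@H](C(=C)C)[C@@]1(C)CCC(=O)OC | intermediate
9 | 4-methylbenzenesulfonylhydrazone of 8 | Cc1ccc(cc1)S(=O)(=O)NN=C1C2OC2C[C@H](C(=C)C)[C@@]1(C)CCC(=O)OC | intermediate
10 | methyl (4R,5R)-4-ethynyl-4-methyl-7-oxo-5-(prop-1-en-2-yl)heptanoate | O=CC[C@H](C(=C)C)[C@](C)(C#C)CCC(=O)OC | intermediate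
11 | 2,2-dimethyl-1,3-dioxane-4,6-dione (Meldrum's acid) | CC1(C)OC(=O)CC(=O)O1 | starting material
12 | methyl (4R,5R)-7-(2,2-dimethyl-4,6-dioxo-1,3-dioxan-5-ylidene)-4-ethynyl-4-methyl-5-(prop-1-en-2-yl)heptanoate | CC1(C)OC(=O)C(=CC[C@H](C(=C)C)[C@](C)(C#C)CCC(=O)OC)C(=O)O1 | intermediate
13 | methyl (4R,5R)-7-(2,2-dimethyl-4,6-dioxo-1,3-dioxan-5-yl)-4-ethynyl-4-methyl-5-(prop-1-en-2-yl)heptanoate | CC1(C)OC(=O)C(CC[C@H](C(=C)C)[C@](C)(C#C)CCC(=O)OC)C(=O)O1 | intermediate
14 | (5R,6R)-6-ethynyl-9-methoxy-6-methyl-9-oxo-5-(prop-1-en-2-yl)nonanoic acid | OC(=O)CCC[C@H](C(=C)C)[C@](C)(C#C)CCC(=O)OC | intermediate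
15 | 1-ethoxyprop-1-yne | CCOC#CC | starting material
16 | methyl (4R,5R)-9-chloro-4-ethynyl-4-methyl-9-oxo-5-(prop-1-en-2-yl)nonanoate | ClC(=O)CCC[C@H](C(=C)C)[C@](C)(C#C)CCC(=O)OC | intermediate
17 | methyl (4R,5R)-4-ethynyl-4-methyl-9-oxo-5-(prop-1-en-2-yl)non-8-enoate (aldoketene) | O=C=CCC[C@H](C(=C)C)[C@](C)(C#C)CCC(=O)OC | intermediate
18 | methyl (4R,5R)-7-(2-ethoxy-3-methyl-4-oxocyclobut-2-en-1-yl)-4-ethynyl-4-methyl-5-(prop-1-en-2-yl)heptanoate | CCOC1=C(C)C(=O)C1CC[C@H](C(=C)C)[C@](C)(C#C)CCC(=O)OC | intermediate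
19 | vinylmagnesium bromide (ethenylmagnesium bromide) | C=C[Mg]Br | starting material
20 | methyl (4R,5R)-7-(4-ethenyl-2-ethoxy-4-hydroxy-3-methylcyclobut-2-en-1-yl)-4-ethynyl-4-methyl-5-(prop-1-en-2-yl)heptanoate | C=CC1(O)C(C)=C(OCC)C1CC[C@H](C(=C)C)[C@](C)(C#C)CCC(=O)OC | intermediate
21 | methyl (4R,5R)-7-(2-ethenyl-3-methyl-4-oxocyclobut-2-en-1-yl)-4-ethynyl-4-methyl-5-(prop-1-en-2-yl)heptanoate | C=CC1=C(C)C(=O)C1CC[C@H](C(=C)C)[C@](C)(C#C)CCC(=O)OC | intermediate
22 | methyl 3-[(1R,2R)-5-ethenyl-1,6-dimethyl-7-oxo-2-(prop-1-en-2-yl)-1,2,3,4,4a,7-hexahydronaphthalen-1-yl]propanoate | C=CC1=C(C)C(=O)C=C2C1CC[C@H](C(=C)C)[C@@]2(C)CCC(=O)OC | intermediate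
23 | methyl 3-[(1R,2R)-5-ethenyl-7-hydroxy-1,6-dimethyl-2-(prop-1-en-2-yl)-1,2,3,4-tetrahydronaphthalen-1-yl]propanoate | C=Cc1c(C)c(O)cc2c1CC[C@H](C(=C)C)[C@@]2(C)CCC(=O)OC | intermediate
24 | trigonochinene C, methyl 3-[(1R,2R,4aR)-5-ethenyl-4a-hydroperoxy-1,6-dimethyl-7-oxo-2-(prop-1-en-2-yl)-1,2,3,4,4a,7-hexahydronaphthalen-1-yl]propanoate | C=CC1=C(C)C(=O)C=C2[C@]1(OO)CC[C@H](C(=C)C)[C@@]2(C)CCC(=O)OC | target

**Totals**

Total step count: 11. Longest linear sequence: 11 steps (the route is fully linear from 1).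

**Steps most likely to fail**

1. Step 10 (bears the label). The terminal alkyne may oligomerise at nickel, or migratory insertion next to quaternary C10 may be too slow, so that the nickelacycle decomposes before ring closure. The fallback closes the two bonds one after the other with known reactions; it sets out from 13 and comes back at 23. The 5-alkyl dioxanedione 13 is cyclised in a Conia-ene reaction (In(NTf2)3 cat., toluene, 80 °C, 6-exo-dig), which makes C8–C9 and gives the spiro methylidene dioxanedione F1. Aqueous pyridine at 100 °C then gives the 2-methylidenecyclohexanecarboxylic acid F2. Under the conditions of step 8, the acid chloride F3 and the conjugated ketene F4 lead with 15 to the spiro ethoxycyclobutenone F5, which is kept at or below room temperature. Under the conditions of step 9, the spiro cyclobutenol F6 gives the spiro vinylcyclobutenone F7. Warming F7 in toluene (80–110 °C) opens the four-membered ring to the dienylketene F8, whose 6π-electrocyclisation makes C11–C12 and gives the cyclohexa-2,4-dienone F9, which tautomerises to 23 (the thermal route from 4-alkenylcyclobutenones to phenols).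

2. Step 11. Facial selectivity at C8 may be poor, and the isopropenyl group may undergo a competing ene oxygenation. The fallback gives up kinetic facial control for a separate-and-recycle loop; it sets out from 23 and comes back at 23. The oxygenation is stopped at partial conversion, 24 is separated by chromatography from its C8 epimer, the epimeric hydroperoxide F10, and F10 is reduced with Zn in AcOH at rt (O–O cleavage to the para-quinol, then reductive rearomatisation) to phenol 23, which is resubmitted.

3. Step 1. Transfer of an alkenyl Grignard reagent to an α-substituted enone may proceed with insufficient enantioselectivity. The fallback moves the stereocontrol from the catalyst to a cleavable auxiliary; it sets out from 1 and comes back at 6. Racemic conjugate addition of 2 to 1 (CuBr·SMe2 cat., THF, −40 °C) gives the racemic trans ketone F11. Condensation with (R)-1-phenylethylamine (the enantiomer expected to match; toluene, TsOH cat., water removal) gives the imine F12 of the (3S) ketone beside its diastereomer. Michael addition to 5 through the secondary enamine tautomer is regiospecific for the substituted α-carbon, and for F12 it should occur on the face anti to both the isopropenyl group and the auxiliary, giving the adduct imine F13, while the mismatched diastereomer should lag behind. Aqueous AcOH hydrolyses F13 to 6.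

**Further compounds**

F1 | step 10 | methyl 3-[(8R,9R)-3,3,8-trimethyl-7-methylidene-1,5-dioxo-9-(prop-1-en-2-yl)-2,4-dioxaspiro[5.5]undecan-8-yl]propanoate | CC1(C)OC(=O)C2(CC[C@H](C(=C)C)[C@@](C)(CCC(=O)OC)C2=C)C(=O)O1
F2 | step 10 | (3R,4R)-3-(3-methoxy-3-oxopropyl)-3-methyl-2-methylidene-4-(prop-1-en-2-yl)cyclohexane-1-carboxylic acid (C1 epimers) | OC(=O)C1CC[C@H](C(=C)C)[C@@](C)(CCC(=O)OC)C1=C
F3 | step 10 | acid chloride of F2 | ClC(=O)C1CC[C@H](C(=C)C)[C@@](C)(CCC(=O)OC)C1=C
F4 | step 10 | methyl 3-[(1R,6R)-1-methyl-2-methylidene-3-(oxomethylidene)-6-(prop-1-en-2-yl)cyclohexyl]propanoate (ketene) | O=C=C1CC[C@H](C(=C)C)[C@@](C)(CCC(=O)OC)C1=C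
F5 | step 10 | methyl 3-[(6R,7R)-3-ethoxy-2,6-dimethyl-5-methylidene-1-oxo-7-(prop-1-en-2-yl)spiro[3.5]non-2-en-6-yl]propanoate | CCOC1=C(C)C(=O)C12CC[C@H](C(=C)C)[C@@](C)(CCC(=O)OC)C2=C
F6 | step 10 | methyl 3-[(6R,7R)-1-ethenyl-3-ethoxy-1-hydroxy-2,6-dimethyl-5-methylidene-7-(prop-1-en-2-yl)spiro[3.5]non-2-en-6-yl]propanoate | C=CC1(O)C(C)=C(OCC)C12CC[C@H](C(=C)C)[C@@](C)(CCC(=O)OC)C2=C
F7 | step 10 | methyl 3-[(6R,7R)-3-ethenyl-2,6-dimethyl-5-methylidene-1-oxo-7-(prop-1-en-2-yl)spiro[3.5]non-2-en-6-yl]propanoate | C=CC1=C(C)C(=O)C12CC[C@H](C(=C)C)[C@@](C)(CCC(=O)OC)C2=C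
F8 | step 10 | dienylketene from ring opening of F7 | O=C=C(C)C(C=C)=C1CC[C@H](C(=C)C)[C@@](C)(CCC(=O)OC)C1=C
F9 | step 10 | methyl 3-[(1R,2R)-5-ethenyl-1,6-dimethyl-7-oxo-2-(prop-1-en-2-yl)-1,2,3,4,7,8-hexahydronaphthalen-1-yl]propanoate | C=CC1=C(C)C(=O)CC2=C1CC[C@H](C(=C)C)[C@@]2(C)CCC(=O)OC
F10 | step 11 | methyl 3-[(1R,2R,4aS)-5-ethenyl-4a-hydroperoxy-1,6-dimethyl-7-oxo-2-(prop-1-en-2-yl)-1,2,3,4,4a,7-hexahydronaphthalen-1-yl]propanoate (C8 epimer of 24) | C=CC1=C(C)C(=O)C=C2[C@@]1(OO)CC[C@H](C(=C)C)[C@@]2(C)CCC(=O)OC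
F11 | step 1 | racemic trans-2-methyl-3-(prop-1-en-2-yl)cyclohexan-1-one | O=C1CCCC(C(=C)C)C1C
F12 | step 1 | (3S)-2-methyl-N-[(1R)-1-phenylethyl]-3-(prop-1-en-2-yl)cyclohexan-1-imine | C[C@H](c1ccccc1)N=C1CCC[C@H](C(=C)C)C1C
F13 | step 1 | methyl 3-[(1R,6R)-1-methyl-2-{[(1R)-1-phenylethyl]imino}-6-(prop-1-en-2-yl)cyclohexyl]propanoate | C[C@H](c1ccccc1)N=C1CCC[C@H](C(=C)C)[C@@]1(C)CCC(=O)OC
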